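**Retrosynthetic overview**
- The target comes from a 17-membered bis(bibenzyl) macrocycle by O-demethylation and a twofold ortho-hydroxylation (ortho-formylation, then Dakin oxidation).
- Key step: ring contraction of an 18-membered aza-macrocycle by nitrogen deletion, which forms the ring B–CH2–CH2–ring C bond; the aza-macrocycle is closed from a seco-dialdehyde and ammonia.
- The seco-dialdehyde comes from an Ullmann ether coupling (ring A–O–ring B) and an SNAr ether formation (ring D–O–ring C); each aldehyde arrives with its ring.
- The ring D–CH2–CH2–ring A bond comes from the benzylic dianion of o-cresol and 3-bromo-4-methoxybenzyl bromide.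
- Ring order: the four benzene rings are bought (p-cresol twice, o-cresol, 2-fluorophenol); the only ring made is the macrocycle (18-membered in step 10, contracted to 17 in step 11).

Assumption: the target has no stereogenic element (no stereocentre, conformationally mobile 17-membered ring), so "single enantiomer" means the achiral compound as drawn; no step creates a stereocentre.

Ring labels: ring A = ring from p-cresol (C-1 carries the bridge to ring D, C-3 and C-4 the oxygens, C-5 the O to ring B); ring B = para-phenylene; ring C = ring from 2-fluorophenol (C-1 carries the bridge to ring B, C-2 the O to ring D, C-3 and C-4 the oxygens); ring D = ortho-phenylene from o-cresol.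

**Route**

Step 1
Reactants: 1 p-cresol (4-methylphenol)
Product: 2 2-bromo-4-methylphenol
Conditions: Br2 (1.0 equiv), CH2Cl2, 0 °C
Reagents that add atoms: bromine, BrBr
Why: Electrophilic aromatic bromination; OH directs ortho because the para position carries the methyl group.

Step 2
Reactants: 2 2-bromo-4-methylphenol
Product: 3 2-bromo-1-methoxy-4-methylbenzene
Conditions: MeI, K2CO3, acetone, 56 °C
Reagents that add atoms: iodomethane, CI
Why: Williamson O-methylation; the methyl ether carries the ring A phenol through the radical, superbase and copper steps.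

Step 3
Reactants: 3 2-bromo-1-methoxy-4-methylbenzene
Product: 4 2-bromo-4-(bromomethyl)-1-methoxybenzene
Conditions: NBS (1.05 equiv), AIBN (cat.), PhCF3, 85 °C
Reagents that add atoms: N-bromosuccinimide, O=C1CCC(=O)N1Br
Why: Wohl–Ziegler benzylic bromination; the ring bromine and the non-polar radical medium suppress nuclear bromination.

Step 4
Reactants: 5 o-cresol (2-methylphenol); 4 2-bromo-4-(bromomethyl)-1-methoxybenzene
Product: 7 2-[2-(3-bromo-4-methoxyphenyl)ethyl]phenol, via dipotassium o-cresol dianion 6 (not isolated)
Conditions: 5 (1.3 equiv), n-BuLi and KOtBu (2.0 equiv each per 5), heptane, 98 °C; then THF, 4, −78 °C to rt; HCl aq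
Reagents that add atoms: none
Why: Lateral (benzylic) dimetalation of the cresol with the n-BuLi/KOtBu superbase followed by SN2 alkylation at carbon (the carbanion is far more nucleophilic than the phenoxide) forms the ring D–CH2–CH2–ring A bond and leaves the ring D OH free.

Step 5
Reactants: 8 2-fluorophenol
Product: 9 2-fluoroanisole (1-fluoro-2-methoxybenzene)
Conditions: MeI, K2CO3, acetone, 56 °C
Reagents that add atoms: iodomethane, CI
Why: Williamson O-methylation; protects the future ring C C-3 oxygen.

Step 6
Reactants: 9 2-fluoroanisole
Product: 11 2-fluoro-3-methoxybenzaldehyde, via aryllithium 10 (not isolated)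
Conditions: n-BuLi, PMDTA, THF, −78 °C; DMF; HCl aq
Reagents that add atoms: N,N-dimethylformamide, CN(C)C=O
Why: Directed ortho-metalation; PMDTA-activated n-BuLi removes the most acidic proton, the one next to fluorine, and DMF formylates the aryllithium.

Step 7
Reactants: 7 2-[2-(3-bromo-4-methoxyphenyl)ethyl]phenol; 11 2-fluoro-3-methoxybenzaldehyde
Product: 12 2-{2-[2-(3-bromo-4-methoxyphenyl)ethyl]phenoxy}-3-methoxybenzaldehyde
Conditions: Cs2CO3, DMSO, 100 °C
Reagents that add atoms: none
Why: SNAr; the fluoride ortho to the formyl group is displaced by the ring D phenoxide (formyl-stabilised Meisenheimer complex), while the aryl bromide is inert.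

Step 8
Reactants: 1 p-cresol
Product: 13 4-hydroxybenzaldehyde
Conditions: O2 (1 atm), CoCl2 (cat.), NaOH, MeOH, 60 °C; HCl aq
Reagents that add atoms: dioxygen, O=O
Why: Cobalt-catalysed aerobic benzylic oxidation of the p-cresolate via its p-quinone methide; it stops at the aldehyde because the product phenolate is deactivated.

Step 9
Reactants: 12 the bromo aldehyde from step 7; 13 4-hydroxybenzaldehyde
Product: 14 2-{2-[2-(3-(4-formylphenoxy)-4-methoxyphenyl)ethyl]phenoxy}-3-methoxybenzaldehyde (seco-dialdehyde)
Conditions: CuI (10 mol %), N,N-dimethylglycine (30 mol %), Cs2CO3, 1,4-dioxane, 100 °C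
Reagents that add atoms: none
Why: Ullmann-type copper-catalysed diaryl ether coupling of the ortho-methoxy aryl bromide with the phenol forms the ring A–O–ring B bond; both aldehydes tolerate the carbonate base.

Step 10
Reactants: 14 seco-dialdehyde
Product: 16 18-membered aza-macrocycle (ring C C-1 and ring B C-4 joined by CH2–NH–CH2; OMe at ring A C-4 and ring C C-3), via macrocyclic aldimine 15 (not isolated)
Conditions: NH3 (2 M in EtOH, 5 equiv), Ti(OiPr)4 (2.2 equiv), THF, 0.002 M, rt; then NaBH4, rt; NH3 aq work-up
Reagents that add atoms: ammonia, N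
Why: Titanium-mediated reductive amination with ammonia, which turns aromatic aldehydes into secondary dibenzylic amines; at high dilution the second C–N bond forms intramolecularly (aldimine 15) and hydride reduction gives the macrocyclic amine.

Step 11
Reactants: 16 18-membered aza-macrocycle
Product: 18 17-membered bis(bibenzyl) macrocycle, O,O'-dimethyl ether (ring B–CH2–CH2–ring C; OMe at ring A C-4 and ring C C-3), via isodiazene 17 (not isolated)
Conditions: N-(benzyloxy)-N-(pivaloyloxy)-4-(trifluoromethyl)benzamide (1.5 equiv), THF, 0.01 M, 45 °C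
Reagents that add atoms: none
Why: Proposed new method: transannular nitrogen deletion used as a macrocyclic ring contraction (18 to 17 ring atoms) — the amine attacks the electrophilic nitrogen of the anomeric amide (pivalate leaves), the adduct collapses with loss of benzyl ester to isodiazene 17, N2 is expelled, and the two benzylic radicals, held together by the ring and lacking β-hydrogens, recombine stepwise (not pericyclic) to the CH2–CH2 bond between rings B and C; the closest known reaction type is anomeric-amide nitrogen deletion of acyclic dibenzylic and small- or medium-ring secondary amines, which to my knowledge has not been shown on a macrocyclic cyclophane-type amine or in bis(bibenzyl) synthesis.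

Step 12
Reactants: 18 macrocyclic dimethyl ether
Product: 19 macrocyclic bis-phenol (OH at ring A C-4 and ring C C-3)
Conditions: BBr3 (6 equiv), CH2Cl2, −78 °C to rt; H2O
Reagents that add atoms: none
Why: Lewis-acid O-demethylation of both aryl methyl ethers; diaryl ethers are inert to BBr3.

Step 13
Reactants: 19 macrocyclic bis-phenol
Product: 20 macrocyclic bis-salicylaldehyde (CHO at ring A C-3 and ring C C-4)
Conditions: MgCl2 (6 equiv), Et3N (12 equiv), (CH2O)n (20 equiv), MeCN, 80 °C; HCl aq
Reagents that add atoms: formaldehyde (as paraformaldehyde), C=O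
Why: Magnesium-mediated ortho-formylation (Casnati–Skattebøl) is ortho-specific, and each phenol has one free ortho position because the other carries the aryloxy group.

Step 14
Reactants: 20 macrocyclic bis-salicylaldehyde
Product: 22 target CNP0114693.0, via bis-formate ester 21 (not isolated)
Conditions: H2O2 (30 % aq, 2.4 equiv), NaOH (2 M aq), THF, 0 °C to rt, under Ar; HCl aq
Reagents that add atoms: hydrogen peroxide, OO
Why: Dakin oxidation; hydroperoxide adds to each o-hydroxybenzaldehyde, the aryl group shifts from carbon to oxygen, and the aryl formates are hydrolysed to the two catechols.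

**Compound list**

1 | p-cresol (4-methylphenol) | Cc1ccc(O)cc1 | starting material
2 | 2-bromo-4-methylphenol | Cc1ccc(O)c(Br)c1 | intermediate
3 | 2-bromo-1-methoxy-4-methylbenzene | COc1ccc(C)cc1Br | intermediate
4 | 2-bromo-4-(bromomethyl)-1-methoxybenzene | COc1ccc(CBr)cc1Br | intermediate
5 | o-cresol (2-methylphenol) | Cc1ccccc1O | starting material
6 | dipotassium o-cresol dianion (benzylic carbanion and phenoxide; not isolated) | [K+].[K+].[CH2-]c1ccccc1[O-] | intermediate
7 | 2-[2-(3-bromo-4-methoxyphenyl)ethyl]phenol | Oc1ccccc1CCc1ccc(OC)c(Br)c1 | intermediate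
8 | 2-fluorophenol | Oc1ccccc1F | starting material
9 | 2-fluoroanisole | COc1ccccc1F | intermediate
10 | (2-fluoro-3-methoxyphenyl)lithium (not isolated) | COc1cccc([Li])c1F | intermediate
11 | 2-fluoro-3-methoxybenzaldehyde | COc1cccc(C=O)c1F | intermediate
12 | 2-{2-[2-(3-bromo-4-methoxyphenyl)ethyl]phenoxy}-3-methoxybenzaldehyde | COc1cccc(C=O)c1Oc1ccccc1CCc1ccc(OC)c(Br)c1 | intermediate
13 | 4-hydroxybenzaldehyde | O=Cc1ccc(O)cc1 | intermediate
14 | seco-dialdehyde, 2-{2-[2-(3-(4-formylphenoxy)-4-methoxyphenyl)ethyl]phenoxy}-3-methoxybenzaldehyde | COc1cccc(C=O)c1Oc1ccccc1CCc1ccc(OC)c(Oc2ccc(C=O)cc2)c1 | intermediate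
15 | macrocyclic (E)-aldimine, CH=N at the ring C carbon and N–CH2 at ring B (not isolated) | COc1cccc2/C=N/Cc3ccc(cc3)Oc3cc(ccc3OC)CCc3ccccc3Oc12 | intermediate
16 | 18-membered aza-macrocycle, CH2–NH–CH2 between ring C C-1 and ring B C-4 | COc1cccc2CNCc3ccc(cc3)Oc3cc(ccc3OC)CCc3ccccc3Oc12 | intermediate
17 | macrocyclic isodiazene (1,1-diazene on the ring nitrogen; not isolated) | COc1cccc2C[N+](=[N-])Cc3ccc(cc3)Oc3cc(ccc3OC)CCc3ccccc3Oc12 | intermediate
18 | 17-membered bis(bibenzyl) macrocycle, dimethyl ether | COc1cccc2CCc3ccc(cc3)Oc3cc(ccc3OC)CCc3ccccc3Oc12 | intermediate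
19 | macrocyclic bis-phenol | Oc1cccc2CCc3ccc(cc3)Oc3cc(ccc3O)CCc3ccccc3Oc12 | intermediate
20 | macrocyclic bis-salicylaldehyde | Oc1c(C=O)ccc2CCc3ccc(cc3)Oc3cc(cc(C=O)c3O)CCc3ccccc3Oc12 | intermediate
21 | macrocyclic bis-formate ester (not isolated) | Oc1c(OC=O)ccc2CCc3ccc(cc3)Oc3cc(cc(OC=O)c3O)CCc3ccccc3Oc12 | intermediate
22 | CNP0114693.0 | Oc1cc2cc(c1O)Oc1ccc(cc1)CCc1ccc(O)c(O)c1Oc1ccccc1CC2 | target

**Step count and risks**

Total step count: 14. Longest linear sequence: 11 steps (1, 2, 3, 4, 7, 9, 10, 11, 12, 13, 14, from p-cresol).

Rings A and C each need two substituents beyond what an eight-atom precursor can carry. One of them (the second OH on each ring) is added for both rings together in the last two steps.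

Three steps most likely to fail:

Step 4 (dianion alkylation). Halogen–metal exchange at the aryl bromide, Wurtz-type homocoupling or O-alkylation could erode the yield. The fallback sets out from 4 and comes back at 7. Compound 4 is heated with PPh3 in toluene to give (3-bromo-4-methoxybenzyl)triphenylphosphonium bromide F1. Commercial phenol (seven heavy atoms) is ortho-formylated (MgCl2, Et3N, paraformaldehyde, MeCN) to salicylaldehyde F2. Wittig olefination of F2 with F1 (K2CO3, 18-crown-6, CH2Cl2) gives (E)-2-[2-(3-bromo-4-methoxyphenyl)ethenyl]phenol F3 (E/Z mixture, drawn as E). Diimide reduction (TsNHNH2, NaOAc, THF/H2O, reflux) saturates the alkene without touching the C–Br bond and gives 7.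

Step 10 (macrocyclising reductive amination with ammonia). Oligomers, the open primary diamine or tertiary amines may compete. The fallback sets out from 14 and comes back at 18, replacing the nitrogen linchpin by sulfur. Compound 14 is reduced with NaBH4 (MeOH) to the seco-diol F4 and converted with PBr3 (CH2Cl2) into the seco-bis(benzylic bromide) F5. Cyclisation with Na2S·9H2O under high dilution (EtOH/toluene) gives the 18-membered thia-macrocycle F6. Photochemical sulfur extrusion (254 nm, P(OMe)3), the classical thiacyclophane ring contraction, then gives 18.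

Step 11 (the proposed nitrogen-deletion ring contraction). Escape of the benzylic radical pair or coupling at ring positions could lower the yield in the large ring. The fallback uses known chemistry, sets out from 14 and comes back at 18. Intramolecular McMurry coupling of 14 (TiCl4, Zn, pyridine, THF, reflux, slow addition) gives the macrocyclic (Z)-stilbene F7 (either alkene isomer serves). Hydrogenation (H2, Pd/C, EtOAc) gives 18.

**Further compounds**

F1 | step 4 | (3-bromo-4-methoxybenzyl)triphenylphosphonium bromide | COc1ccc(C[P+](c2ccccc2)(c2ccccc2)c2ccccc2)cc1Br.[Br-]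
F2 | step 4 | salicylaldehyde (2-hydroxybenzaldehyde) | O=Cc1ccccc1O
F3 | step 4 | (E)-2-[2-(3-bromo-4-methoxyphenyl)ethenyl]phenol | Oc1ccccc1/C=C/c1ccc(OC)c(Br)c1
F4 | step 10 | seco-diol (both formyl groups of 14 reduced to CH2OH) | COc1cccc(CO)c1Oc1ccccc1CCc1ccc(OC)c(Oc2ccc(CO)cc2)c1
F5 | step 10 | seco-bis(benzylic bromide) | COc1cccc(CBr)c1Oc1ccccc1CCc1ccc(OC)c(Oc2ccc(CBr)cc2)c1
F6 | step 10 | 18-membered thia-macrocycle (CH2–S–CH2 between ring C C-1 and ring B C-4) | COc1cccc2CSCc3ccc(cc3)Oc3cc(ccc3OC)CCc3ccccc3Oc12
F7 | step 11 | macrocyclic (Z)-stilbene (CH=CH between ring C C-1 and ring B C-4) | COc1cccc2/C=C\c3ccc(cc3)Oc3cc(ccc3OC)CCc3ccccc3Oc12
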